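**Assumptions (one line each)**
- The target's carbinol is (S). From the SMILES, the priorities are OH > butenolide C3 > aryl > H.
- The exocyclic alkene is Z, with the aryl cis to the ring oxygen, as in the rubrolide family.
- (3-Bromo-4-hydroxyphenyl)boronic acid is treated as commercially available.

**Retrosynthetic overview**
1. The (S)-carbinol comes last, by asymmetric transfer hydrogenation of the 3-aroyl ketone.
2. The Z-5-arylidene comes from a Knoevenagel-type condensation of the acidic C5-H2 of a 3-aroyl-4-aryl-butenolide with an aldehyde.
3. The 4-aryl group comes from Suzuki coupling of a 4-triflyloxy butenolide.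
4. The only ring is the butenolide of commercial tetronic acid, and C3 is C-acylated with an aroyl group first.
5. All three bromoarenes are carried in from commercial building blocks, so no late bromination or protecting groups are needed.

---

**Step 1**
Reactants: 1 (tetronic acid, 4-hydroxyfuran-2(5H)-one); 2 (3,5-dibromo-4-methoxybenzoic acid)
Product: 3, 3-(3,5-dibromo-4-methoxybenzoyl)-4-hydroxyfuran-2(5H)-one
Conditions: DCC, DMAP, CH2Cl2, 0 °C to rt
Reagents that add atoms: none (DCC is only a dehydrating agent)
Why: Carbodiimide coupling forms the O-acyl tetronate, and DMAP-mediated O-to-C acyl migration gives the chelated 3-acyl tetronic acid (Jones-type C-acylation). There is no stereocenter.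

**Step 2**
Reactants: 3; 4 (triflic anhydride)
Product: 5, 3-(3,5-dibromo-4-methoxybenzoyl)-4-(trifluoromethanesulfonyloxy)furan-2(5H)-one
Conditions: Tf2O, DIPEA, CH2Cl2, −78 to 0 °C
Reagents that add atoms: Tf2O, O=S(=O)(OS(=O)(=O)C(F)(F)F)C(F)(F)F, which is compound 4
Why: The acidic vinylogous-acid 4-OH is O-sulfonylated to give an enol triflate, which is a good Suzuki electrophile. There is no stereocenter.

**Step 3**
Reactants: 5; 6 ((3-bromo-4-hydroxyphenyl)boronic acid)
Product: 7, 3-(3,5-dibromo-4-methoxybenzoyl)-4-(3-bromo-4-hydroxyphenyl)furan-2(5H)-one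
Conditions: Pd(PPh3)4 (5 mol%), K3PO4, dioxane/H2O, 45 °C
Reagents that add atoms: none (the aryl group comes from 6)
Why: Suzuki–Miyaura coupling occurs at the highly activated enol triflate. The aryl bromides do not react at this temperature, because the phenoxide ring is electron-rich and the dibromoanisole is hindered and deactivated. There is no stereocenter.

**Step 4**
Reactants: 7; 8 (3-bromo-4-hydroxybenzaldehyde)
Product: 9, (Z)-3-(3,5-dibromo-4-methoxybenzoyl)-4-(3-bromo-4-hydroxyphenyl)-5-(3-bromo-4-hydroxybenzylidene)furan-2(5H)-one
Conditions: piperidine (cat.), AcOH, toluene, 80–100 °C, Dean–Stark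
Reagents that add atoms: none (water is lost)
Why: Knoevenagel-type condensation at the doubly vinylogous-acidic C5-H2, followed by E1cB dehydration. The Z-arylidene is the thermodynamic isomer, and this sets the alkene geometry of the target.

**Step 5**
Reactants: 9
Product: 10, target, (S)-3-[(3,5-dibromo-4-methoxyphenyl)(hydroxy)methyl]-4-(3-bromo-4-hydroxyphenyl)-5-(Z)-(3-bromo-4-hydroxybenzylidene)furan-2(5H)-one
Conditions: RuCl[(R,R)-TsDPEN](p-cymene) (2 mol%), HCO2H/Et3N (5:2), CH2Cl2, 30 °C
Reagents that add atoms: none (formate supplies only H)
Why: Noyori asymmetric transfer hydrogenation of the diaryl-type ketone. The Ru–H delivers hydride to one face of the ketone, with the unhindered aryl group oriented toward the catalyst arene and the tetrasubstituted butenolide occupying the other side. By analogy with (S,S)-catalyst giving (S)-1-phenylethanol, and allowing for the priority swap here, the (R,R)-catalyst is predicted to give the (S)-carbinol. This is the only stereocenter, and nothing later touches it. The absolute configuration should be checked by Mosher analysis or X-ray.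

---

**Compound list**

| No. | Name | SMILES | Role |
|---|---|---|---|
| 1 | Tetronic acid (4-hydroxyfuran-2(5H)-one) | O=C1C=C(O)CO1 | starting material |
| 2 | 3,5-Dibromo-4-methoxybenzoic acid | COc1c(Br)cc(C(=O)O)cc1Br | starting material |
| 3 | 3-(3,5-Dibromo-4-methoxybenzoyl)-4-hydroxyfuran-2(5H)-one | COc1c(Br)cc(C(=O)C2=C(O)COC2=O)cc1Br | intermediate |
| 4 | Triflic anhydride | O=S(=O)(OS(=O)(=O)C(F)(F)F)C(F)(F)F | starting material |
| 5 | 4-Triflyloxy-3-aroylfuran-2(5H)-one | COc1c(Br)cc(C(=O)C2=C(OS(=O)(=O)C(F)(F)F)COC2=O)cc1Br | intermediate |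
| 6 | (3-Bromo-4-hydroxyphenyl)boronic acid | OB(O)c1ccc(O)c(Br)c1 | starting material |
| 7 | 3-Aroyl-4-(3-bromo-4-hydroxyphenyl)furan-2(5H)-one | COc1c(Br)cc(C(=O)C2=C(c3ccc(O)c(Br)c3)COC2=O)cc1Br | intermediate |
| 8 | 3-Bromo-4-hydroxybenzaldehyde | O=Cc1ccc(O)c(Br)c1 | starting material |
| 9 | (Z)-5-Arylidene-3-aroyl-4-aryl butenolide (ketone) | COc1c(Br)cc(C(=O)C2=C(c3ccc(O)c(Br)c3)/C(=C/c3ccc(O)c(Br)c3)OC2=O)cc1Br | intermediate |
| 10 | Target (S)-carbinol | COc1c(Br)cc([C@H](O)C2=C(c3ccc(O)c(Br)c3)/C(=C/c3ccc(O)c(Br)c3)OC2=O)cc1Br | target |

**Total steps:** 5. **Longest linear sequence:** 5 (from 1 via 3, 5, 7, 9 to 10).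

**Three steps most likely to fail, with fallbacks**
1. **Step 5 (enantioselectivity and chemoselectivity).** The ketone is flanked by a tetrasubstituted butenolide, so the ee may be modest, or the conjugated arylidene may be reduced.
   - Fallback: reduce 9 non-selectively with NaBH4/CeCl3, then separate the enantiomers by preparative chiral HPLC or lipase-catalysed acylation. Alternatively, make the 3-formyl analogue and add the aryl group enantioselectively.
2. **Steps 2–3 (triflation and Suzuki of the highly electrophilic 3-acyl enol triflate).** Triflation may occur on the exocyclic enol oxygen, or the triflate may hydrolyse or couple poorly.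
   - Fallback: change the order. Build the rubrolide core first (tetronic acid to 4-tosylate, Suzuki, then Knoevenagel condensation). Then brominate C3, do a Br/Mg exchange with iPrMgCl·LiCl at −78 °C, and add to 3,5-dibromo-4-methoxybenzaldehyde. Oxidise the resulting racemic alcohol to the ketone and use the ATH of step 5.
3. **Step 4 (condensation with a free-phenol aldehyde).** Phenoxide formation deactivates the aldehyde, and the product may be a Z/E mixture.
   - Fallback: use a vinylogous Mukaiyama aldol. Convert 7 to its 2-silyloxyfuran (TBSOTf, Et3N), add the TBS-protected aldehyde, then dehydrate. Remove the TBS group after the carbinol is set, using HF·pyridine.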